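The readings are calculated with constants of no real substance.

1. The protic impurity stands to the starting material as 0.500, and my next run hangs on that ratio.

the same everywhere: starting material 0.071 M; gas phase 20 mM (held); protic impurity 0.0355 M; catalyst 0.43 mol%

| flask | remark | time |
|---|---|---|
| east | the very flask that is asked about, followed so far |  |
| flask |  | 2.0 h |

east run (percent of the starting material charged)

| time / min | target / % |
|---|---|
| 2.50 | 1.1 |
| 8.00 | 7.6 |
| 12.0 | 11.4 |
| 20.0 | 14.4 |
| 30.0 | 20.0 |
| 40.0 | 21.3 |

(each reading ± 1 percentage point)

- at the start none of the gas phase is in solution

* the target standing at 2.0 h, as a percentage of the starting material charged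
* the change that raises the amount of target at 2.0 h, in percent of the starting material charged most ("none" if none brings more than 2 percentage points) (cedar / birch / alder / none)
* amount of target at 2.0 h, in percent of the starting material charged, after cedar

- cedar: doubling the transfer coefficient of the gas phase, all else as stated
- birch: doubling the amount of catalyst, all else as stated
- alder: doubling the saturation concentration of gas phase, all else as stated

2. Suppose the impurity takes starting material one for one. Then the target can reach 50.0 % of the charge. Per catalyst that is 116 turnovers: the turnover ceiling.

3. The east flask has 49.5 turnovers at its last reading. Between its readings at 20.0 min and 40.0 min it makes 0.802 min⁻¹, with 74.8 turnovers of room midway.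

4. I take the pace as proportional to the room, which gives 0.0107 min⁻¹. By 2.0 h the room shrinks to 0.424 of itself. My reckoning is 88.0 turnovers, or 37.8 % target.

5. The forecast says 25 %, lower than my figure, on the ground that "the catalyst appears to be dying". It picks birch and gives 25.5 % after cedar. I also pick birch.

6. If the pace follows the catalyst, my reckoning puts birch at 2.0 h where it puts the east flask at twice that time: 46.6 %. That gain of 8.8 percentage points is more than the margin. I charge birch next.

The flask gives 39.1 %, with birch best by 9.4 points and 39.6 % after cedar.

    gas phase ⇌ dissolved gas, rate k1*(csat - [dissolved gas]) (kL = 0.0180 s⁻¹)
    starting material + dissolved gas + catalyst → catalyst + target (k = 37.0 M⁻² s⁻¹)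
    2 dissolved gas → self-condensation product (k = 0.0210 M⁻¹ s⁻¹)
    starting material + dissolved gas → uncatalysed product (k = 8.20 × 10⁻⁴ M⁻¹ s⁻¹)
    starting material + protic impurity → quenched substrate (k = 0.0400 M⁻¹ s⁻¹)

The east flask holds 90.9 turnovers at 2.0 h, with its catalyst at 100 %. The main reason for the shortfall is the quenching of starting material by the protic impurity. The run without that step gives 74.8 %, which is 174 turnovers, above the ceiling. With it, quenched substrate stands at 49.8 % and 0.474 % of the impurity remains. Left until 20.0 h, the same flask reaches 109 turnovers, below the ceiling of 116, with uncatalysed product at 3.39 %.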